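**Retrosynthetic overview**
1. Target 17 ⇒ O‑methylation of flavonol 16 ⇒ C3‑oxygenation of the C2=C3 bond of 5,6,7,8‑tetramethoxyflavone 14. The C3–O bond is added after ring closure because 6'‑methoxychalcones tend to give aurones under alkaline H2O2.
2. 14 ⇒ oxidative oxa‑Michael closure of ring C (O1–C2 bond) from 2'‑hydroxychalcone 12.
3. 12 ⇒ key C–C bond (future C2–C3): crossed aldol (Claisen–Schmidt) condensation of acetophenone 9 with benzaldehyde 10.
4. 9 ⇒ Friedel–Crafts acetylation with chelation‑controlled ortho‑demethylation of pentamethoxybenzene 7 ⇒ formylation, Baeyer–Villiger oxidation and methylation starting from 3,4,5‑trimethoxyphenol 1.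
5. Ring order: rings A (from 1) and B (from 10) are bought, and ring C is the only ring built (step 7).

Assumption: the target has no stereocentre or stereoaxis and is achiral, so no enantiocontrol is needed. The sp3 intermediates 11, 13 and 15 are racemic and are flattened again later in the route.

**Step 1**
Reactants: 1 3,4,5‑trimethoxyphenol
Product: 2 1,2,3,5‑tetramethoxybenzene
Conditions: MeI (1.5 equiv), K2CO3 (2 equiv), acetone, reflux
Reagents that add atoms: iodomethane CI
Why: Williamson O‑methylation of the only acidic OH is essentially quantitative and forms no stereocentre.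

**Step 2**
Reactants: 2 1,2,3,5‑tetramethoxybenzene
Product: 4 2,3,4,6‑tetramethoxybenzaldehyde, via benzylidene iminium chloride 3 (not isolated)
Conditions: POCl3 (1.3 equiv), DMF, 0 °C → rt; then ice–H2O
Reagents that add atoms: N,N‑dimethylformamide CN(C)C=O; water O
Why: Vilsmeier–Haack formylation attacks one of the two equivalent, strongly activated ring C–H positions, so hydrolysis of 3 gives a single regioisomer and no stereocentre.

**Step 3**
Reactants: 4 2,3,4,6‑tetramethoxybenzaldehyde
Product: 6 2,3,4,6‑tetramethoxyphenol, via aryl formate 5 (not isolated)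
Conditions: mCPBA (1.2 equiv), CH2Cl2, 0 °C → rt; then MeOH, conc. HCl (cat.), N2, rt
Reagents that add atoms: 3‑chloroperoxybenzoic acid O=C(OO)c1cccc(Cl)c1
Why: In this Baeyer–Villiger (Dakin‑type) oxidation the electron‑rich aryl group migrates in preference to H, and acid‑catalysed methanolysis of 5 frees the phenol without exposing it to base and air; no stereocentre is formed.

**Step 4**
Reactants: 6 2,3,4,6‑tetramethoxyphenol
Product: 7 1,2,3,4,5‑pentamethoxybenzene
Conditions: MeI (1.5 equiv), K2CO3 (2 equiv), acetone, N2, reflux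
Reagents that add atoms: iodomethane CI
Why: Williamson O‑methylation caps the oxidation‑sensitive phenol and gives a C2v‑symmetric arene with a single ring C–H; no stereocentre is formed.

**Step 5**
Reactants: 7 1,2,3,4,5‑pentamethoxybenzene
Product: 9 1‑(2‑hydroxy‑3,4,5,6‑tetramethoxyphenyl)ethan‑1‑one, via pentamethoxyacetophenone 8 (not isolated)
Conditions: AcCl (1.3 equiv), AlCl3 (2.5 equiv), Et2O, 0 °C → rt; then ice/aq HCl
Reagents that add atoms: acetyl chloride CC(=O)Cl
Why: Friedel–Crafts acylation can occur only at the one free position, and AlCl3 chelated between the ketone O and an ortho OMe then cleaves that ether alone (the two ortho OMe groups are symmetry‑equivalent), while the resulting aluminium phenolate chelate resists a second cleavage; no stereocentre is formed.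

**Step 6 (key C–C bond)**
Reactants: 9 1‑(2‑hydroxy‑3,4,5,6‑tetramethoxyphenyl)ethan‑1‑one; 10 benzaldehyde
Product: 12 (E)‑2'‑hydroxy‑3',4',5',6'‑tetramethoxychalcone, via aldol adduct 11 (not isolated)
Conditions: KOH (50 % aq, excess), EtOH, rt, 24–48 h; then dil. HCl
Reagents that add atoms: none
Why: In this Claisen–Schmidt crossed aldol condensation only 9 can enolise and only 10 is a reactive non‑enolisable electrophile, and E1cB dehydration of racemic 11 removes its stereocentre and gives the conjugated (E)‑enone under thermodynamic control.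

**Step 7**
Reactants: 12 (E)‑2'‑hydroxy‑3',4',5',6'‑tetramethoxychalcone
Product: 14 5,6,7,8‑tetramethoxyflavone, via flavanone 13 (not isolated)
Conditions: I2 (10 mol %), DMSO, 130 °C, 2–4 h; then aq Na2S2O3
Reagents that add atoms: none
Why: In this I2/DMSO oxidative cyclisation a 6‑endo oxa‑Michael closure gives racemic 13, and iodine‑mediated dehydrogenation (DMSO as terminal oxidant) then aromatises the pyranone and erases the C2 stereocentre.

**Step 8**
Reactants: 14 5,6,7,8‑tetramethoxyflavone
Product: 16 3‑hydroxy‑5,6,7,8‑tetramethoxyflavone, via flavone epoxide 15 (not isolated)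
Conditions: DMDO (ca. 0.08 M in acetone, 3 equiv in portions), CH2Cl2, 0 °C → rt, dark; concentrate; then p‑TsOH·H2O (cat.), CH2Cl2, rt
Reagents that add atoms: dimethyldioxirane CC1(C)OO1
Why: Neutral dioxirane epoxidation of the C2=C3 enol‑ether bond is followed by acid‑catalysed opening at C2 (an oxocarbenium ion stabilised by O1 and phenyl) and loss of H‑3, which gives the flavonol and erases both stereocentres of racemic 15; ring A has no C–H that could be hydroxylated.

**Step 9**
Reactants: 16 3‑hydroxy‑5,6,7,8‑tetramethoxyflavone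
Product: 17 3,5,6,7,8‑pentamethoxyflavone
Conditions: MeI (2 equiv), K2CO3 (3 equiv), acetone, reflux
Reagents that add atoms: iodomethane CI
Why: Williamson O‑methylation of the acidic enolic 3‑OH is the only reaction available and gives the achiral target.

**Compound list**
1 | 3,4,5‑trimethoxyphenol | COc1cc(O)cc(OC)c1OC | starting material
2 | 1,2,3,5‑tetramethoxybenzene | COc1cc(OC)c(OC)c(OC)c1 | intermediate
3 | N,N‑dimethyl‑(2,3,4,6‑tetramethoxybenzylidene)iminium chloride (not isolated) | COc1cc(OC)c(C=[N+](C)C)c(OC)c1OC.[Cl-] | intermediate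
4 | 2,3,4,6‑tetramethoxybenzaldehyde | COc1cc(OC)c(C=O)c(OC)c1OC | intermediate
5 | 2,3,4,6‑tetramethoxyphenyl formate (not isolated) | COc1cc(OC)c(OC=O)c(OC)c1OC | intermediate
6 | 2,3,4,6‑tetramethoxyphenol | COc1cc(OC)c(O)c(OC)c1OC | intermediate
7 | 1,2,3,4,5‑pentamethoxybenzene | COc1cc(OC)c(OC)c(OC)c1OC | intermediate
8 | 1‑(2,3,4,5,6‑pentamethoxyphenyl)ethan‑1‑one (not isolated) | COc1c(OC)c(OC)c(C(C)=O)c(OC)c1OC | intermediate
9 | 1‑(2‑hydroxy‑3,4,5,6‑tetramethoxyphenyl)ethan‑1‑one | COc1c(O)c(C(C)=O)c(OC)c(OC)c1OC | intermediate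
10 | benzaldehyde | O=Cc1ccccc1 | starting material
11 | 3‑hydroxy‑1‑(2‑hydroxy‑3,4,5,6‑tetramethoxyphenyl)‑3‑phenylpropan‑1‑one (racemic, not isolated) | COc1c(O)c(C(=O)CC(O)c2ccccc2)c(OC)c(OC)c1OC | intermediate
12 | (E)‑2'‑hydroxy‑3',4',5',6'‑tetramethoxychalcone | COc1c(O)c(C(=O)/C=C/c2ccccc2)c(OC)c(OC)c1OC | intermediate
13 | 5,6,7,8‑tetramethoxyflavanone (racemic, not isolated) | COc1c(OC)c(OC)c2c(c1OC)OC(c1ccccc1)CC2=O | intermediate
14 | 5,6,7,8‑tetramethoxyflavone | COc1c(OC)c(OC)c2c(=O)cc(-c3ccccc3)oc2c1OC | intermediate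
15 | 2,3‑epoxy‑5,6,7,8‑tetramethoxyflavanone (racemic, epoxide necessarily cis‑fused, not isolated) | COc1c(OC)c(OC)c2c(c1OC)OC1(c3ccccc3)OC1C2=O | intermediate
16 | 3‑hydroxy‑5,6,7,8‑tetramethoxyflavone | COc1c(OC)c(OC)c2c(=O)c(O)c(-c3ccccc3)oc2c1OC | intermediate
17 | 3,5,6,7,8‑pentamethoxyflavone | COc1c(OC)c(OC)c2c(=O)c(OC)c(-c3ccccc3)oc2c1OC | target

**Total step count:** 9. **Longest linear sequence:** 9 steps (1 → 17; benzaldehyde 10 is bought).

**Three steps most likely to fail**

*Step 8 (C3‑oxygenation).* The C2=C3 bond is a vinylogous ester and epoxidises slowly, and the excess oxidant that this requires may attack the electron‑rich ring A.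
The fallback sets out from 14 and comes back at 16, replacing the electrophilic oxidation with an anionic borylation–oxidation.
- 14 is deprotonated at C3 with LDA in THF at −78 °C to give 3‑lithio‑5,6,7,8‑tetramethoxyflavone F1.
- Trapping with B(OMe)3 gives dimethyl (5,6,7,8‑tetramethoxy‑4‑oxo‑2‑phenyl‑4H‑chromen‑3‑yl)boronate F2.
- Oxidation in the same pot with AcOH/30 % H2O2 at 0 °C → rt gives 16.

*Step 5 (acylation with mono‑demethylation).* AlCl3 may cleave a second ortho OMe or an inner OMe group.
The fallback sets out from 1 and comes back at 9. It needs no demethylation, because the phenol OH of 1 is retained, and it also bypasses steps 1–4.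
- 1 is C‑acetylated ortho to OH with AcOH/BF3·OEt2 at 90 °C (both ortho positions are equivalent) to give 1‑(2‑hydroxy‑4,5,6‑trimethoxyphenyl)ethan‑1‑one F3.
- NBS in MeCN at 0 °C brominates the only free ring position to give 1‑(3‑bromo‑2‑hydroxy‑4,5,6‑trimethoxyphenyl)ethan‑1‑one F4.
- Ullmann‑type methoxylation (NaOMe, CuBr cat., DMF/MeOH, 110 °C) replaces Br by OMe and gives 9.

*Step 3 (Baeyer–Villiger oxidation to the phenol).* Aldehyde 4 and especially phenol 6 are so electron‑rich that peracid or air can over‑oxidise them to methoxyquinones.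
The fallback sets out from 2 and comes back at 7, so no free phenol or oxidant is involved and compounds 4 and 6 are skipped.
- 2 is monobrominated with NBS (1.0 equiv, MeCN, 0 °C) at one of its two equivalent positions to give 2‑bromo‑1,3,4,5‑tetramethoxybenzene F5.
- Copper‑catalysed methoxylation (NaOMe, CuBr cat., DMF/MeOH, 110 °C) converts this directly into 7.

**Further compounds**
F1 | step 8 | 3‑lithio‑5,6,7,8‑tetramethoxyflavone | [Li]c1c(-c2ccccc2)oc2c(OC)c(OC)c(OC)c(OC)c2c1=O
F2 | step 8 | dimethyl (5,6,7,8‑tetramethoxy‑4‑oxo‑2‑phenyl‑4H‑chromen‑3‑yl)boronate | COB(OC)c1c(-c2ccccc2)oc2c(OC)c(OC)c(OC)c(OC)c2c1=O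
F3 | step 5 | 1‑(2‑hydroxy‑4,5,6‑trimethoxyphenyl)ethan‑1‑one | COc1cc(O)c(C(C)=O)c(OC)c1OC
F4 | step 5 | 1‑(3‑bromo‑2‑hydroxy‑4,5,6‑trimethoxyphenyl)ethan‑1‑one | COc1c(Br)c(O)c(C(C)=O)c(OC)c1OC
F5 | step 3 | 2‑bromo‑1,3,4,5‑tetramethoxybenzene | COc1cc(OC)c(Br)c(OC)c1OC
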